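**Retrosynthetic overview**
1. Last disconnection: the two catechol O–H groups go back to benzyl ethers, removed by hydrogenolysis. No ring is formed in the route. The only ring, the benzene ring of the 2,3-dihydroxybenzoate, is bought as 2,3-bis(benzyloxy)benzoic acid.
2. Key disconnection: C10–C11, in the middle of the 20-methylhenicosyl chain. Each of these CH2 groups goes back to CH2–CO2H, which gives 11-(aroyloxy)undecanoic acid and 11-methyldodecanoic acid. The two acids are joined by a Ni-electrocatalytic doubly decarboxylative C(sp3)–C(sp3) coupling with the aryl ester already in place.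
3. Enabling feature: an unbroken run of nineteen CH2 groups (C1–C19) lies between the ester oxygen and the isopropyl terminus. C10 and C11 are unhindered, non-stereogenic methylenes, at least eight CH2 groups away from the ester O, the benzene ring and the branch point C20. Both halves are therefore ordinary primary alkyl radicals with no cyclisation, fragmentation or stereochemical issue.
4. The two acids come from carboxylate alkylation with 11-bromoundecan-1-ol followed by alcohol-to-acid oxidation, and from Cu-catalysed coupling of isopentylmagnesium bromide with 8-bromooctanoic acid.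

Key step: step 4

Remark: the target has no stereocentre and no stereogenic double bond. It is achiral, so the structure as given is reached without any stereocontrol.

Step 1
Reactants: 1 8-bromooctanoic acid; 2 isopentylmagnesium bromide (3-methylbutylmagnesium bromide)
Product: 3 11-methyldodecanoic acid
Conditions: 2 (2.3 equiv), Li2CuCl4 (3 mol %), NMP (4 equiv), THF, −20 °C to rt; then 1 M HCl
Reagents that add atoms: none
Why: Copper-catalysed Kochi-type sp3–sp3 cross-coupling of a primary alkyl Grignard reagent with a primary alkyl bromide, a reaction type with close precedent on ω-bromo acids, in which one equivalent of 2 is spent on the carboxyl proton and the carboxylate stays inert at low temperature; no stereocentre is formed.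

Step 2
Reactants: 4 2,3-bis(benzyloxy)benzoic acid; 5 11-bromoundecan-1-ol
Product: 6 11-hydroxyundecyl 2,3-bis(benzyloxy)benzoate
Conditions: K2CO3 (1.5 equiv), DMF, 60 °C
Reagents that add atoms: none
Why: SN2 O-alkylation of a carboxylate by a primary bromide, in which carbonate cannot deprotonate the free primary alcohol, so only the carboxylate acts as nucleophile; no stereocentre is formed.

Step 3
Reactants: 6 11-hydroxyundecyl 2,3-bis(benzyloxy)benzoate
Product: 8 11-{[2,3-bis(benzyloxy)benzoyl]oxy}undecanoic acid, via aldehyde 7 (not isolated)
Conditions: TEMPO (20 mol %), PhI(OAc)2 (2.5 equiv), CH2Cl2/H2O 2:1, rt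
Reagents that add atoms: water, O
Why: Oxoammonium (TEMPO/hypervalent iodine) oxidation of a primary alcohol through the aldehyde and its hydrate to the carboxylic acid, mild enough to leave the benzoate ester, the benzyl aryl ethers and the non-phenolic arene untouched; no stereocentre is formed.

Step 4
Reactants: 8 11-{[2,3-bis(benzyloxy)benzoyl]oxy}undecanoic acid (1 equiv); 3 11-methyldodecanoic acid (3 equiv)
Product: 11 20-methylhenicosyl 2,3-bis(benzyloxy)benzoate, via iso-acid NHPI ester 9 (not isolated), via benzoate-acid NHPI ester 10 (not isolated)
Conditions: N-hydroxyphthalimide (4 equiv), DIC (4 equiv), DMAP (cat.), CH2Cl2, rt, evaporate; then NiCl2·6H2O (20 mol %), 4,4′,4″-tri-tert-butyl-2,2′:6′,2″-terpyridine (20 mol %), NaI, DMF/THF, undivided cell, (+)Zn/(−)RVC, constant current, ca. 3 F per mol of ester, rt, Ar; then 1 M HCl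
Reagents that add atoms: N-hydroxyphthalimide, O=C1c2ccccc2C(=O)N1O (adds atoms to 9 and 10 only; none of them remains in 11)
Why: DIC condenses both acids with N-hydroxyphthalimide to the redox-active esters 9 and 10; cathodically generated low-valent (terpyridine)nickel transfers one electron to each ester, N–O cleavage and loss of CO2 release the primary 10-methylundecyl and 10-(aroyloxy)decyl radicals, these are captured in turn at nickel, and reductive elimination from the dialkylnickel species forms the C10–C11 bond while the zinc anode supplies the electrons. The closest known reaction type is the Ni-electrocatalytic doubly decarboxylative cross-coupling of two alkyl redox-active esters generated in situ, the reductive counterpart of the mixed Kolbe electrolysis, which is established for primary–primary pairs. No ring is closed and no stereocentre is created. The selectivity needed is hetero- over homo-coupling: the two radicals are electronically alike, so it is set by stoichiometry (excess of the cheap acid 3), and the three possible coupling products carry zero, one or two aryl ester groups, which should make chromatographic separation simple. Chemoselectivity rests on the substrate and the cell: the mildly reducing medium should leave the benzoate ester and the benzyl aryl ethers untouched, whereas an anodic Kolbe potential would threaten the electron-rich ring; the tridentate ligand suppresses β-hydride elimination; and the radical site lies ten carbons from the ring and the ester oxygen, so no cyclisation or fragmentation competes.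

Step 5
Reactants: 11 20-methylhenicosyl 2,3-bis(benzyloxy)benzoate
Product: 12 Gentiside A (20-methylhenicosyl 2,3-dihydroxybenzoate)
Conditions: H2 (1 atm), 10 % Pd/C, THF/EtOH 1:1, rt; filtration under Ar
Reagents that add atoms: none
Why: Catalytic hydrogenolysis of the two benzyl aryl ethers under neutral conditions, which cannot touch the saturated chain or the non-benzylic alkyl ester and frees the catechol only at the end; no stereocentre is involved.

**Compound list**
1 | 8-bromooctanoic acid | OC(=O)CCCCCCCBr | starting material
2 | isopentylmagnesium bromide | CC(C)CC[Mg]Br | starting material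
3 | 11-methyldodecanoic acid | CC(C)CCCCCCCCCC(=O)O | intermediate
4 | 2,3-bis(benzyloxy)benzoic acid | OC(=O)c1cccc(OCc2ccccc2)c1OCc3ccccc3 | starting material
5 | 11-bromoundecan-1-ol | OCCCCCCCCCCCBr | starting material
6 | 11-hydroxyundecyl 2,3-bis(benzyloxy)benzoate | OCCCCCCCCCCCOC(=O)c1cccc(OCc2ccccc2)c1OCc3ccccc3 | intermediate
7 | 11-oxoundecyl 2,3-bis(benzyloxy)benzoate | O=CCCCCCCCCCCOC(=O)c1cccc(OCc2ccccc2)c1OCc3ccccc3 | intermediate
8 | 11-{[2,3-bis(benzyloxy)benzoyl]oxy}undecanoic acid | OC(=O)CCCCCCCCCCOC(=O)c1cccc(OCc2ccccc2)c1OCc3ccccc3 | intermediate
9 | 1,3-dioxoisoindolin-2-yl 11-methyldodecanoate | CC(C)CCCCCCCCCC(=O)ON1C(=O)c2ccccc2C1=O | intermediate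
10 | 1,3-dioxoisoindolin-2-yl 11-{[2,3-bis(benzyloxy)benzoyl]oxy}undecanoate | O=C(CCCCCCCCCCOC(=O)c1cccc(OCc2ccccc2)c1OCc3ccccc3)ON4C(=O)c5ccccc5C4=O | intermediate
11 | 20-methylhenicosyl 2,3-bis(benzyloxy)benzoate | CC(C)CCCCCCCCCCCCCCCCCCCOC(=O)c1cccc(OCc2ccccc2)c1OCc3ccccc3 | intermediate
12 | Gentiside A, 20-methylhenicosyl 2,3-dihydroxybenzoate | CC(C)CCCCCCCCCCCCCCCCCCCOC(=O)c1cccc(O)c1O | target

Total step count: 5. Longest linear sequence: 4 steps (4 and 5 to 6, 8, 11, 12).

**Steps most likely to fail**

Step 4. Several things may go wrong:
- Statistical homo-coupling may consume the valuable partner.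
- The radicals may be lost by premature reduction or hydrogen abstraction.
- The activated esters may hydrolyse.
- The waxy product may foul the cathode.

The fallback sets out from 3 and comes back at 11. It replaces the two like partners by a nucleophile and a radical precursor. Acid 3 would undergo Hunsdiecker-type decarboxylative iodination (PhI(OAc)2, I2, 1,2-dichloroethane, visible light, reflux) to 1-iodo-10-methylundecane F1. Magnesium in Et2O would convert this into 10-methylundecylmagnesium iodide F2, and ZnCl2 (0.5 equiv) would give bis(10-methylundecyl)zinc F3. Ester 10 would this time be made from 8 with N-hydroxyphthalimide and DIC and isolated. It would then be coupled with F3 in a nickel-catalysed decarboxylative Negishi-type alkyl–alkyl coupling (NiCl2·glyme, 4,4′-di-tert-butyl-2,2′-bipyridine, THF/DMF, rt). This forms the same C10–C11 bond and gives 11.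

Step 1. The magnesium carboxylate may precipitate and stall the coupling. Reduction or elimination of the bromide and homo-coupling of the Grignard reagent may then take over. The fallback sets out from 1 and comes back at 3. It replaces the sp3–sp3 coupling by olefination and hydrogenation. Acid 1 and PPh3 (MeCN, reflux) would give (7-carboxyheptyl)triphenylphosphonium bromide F4. A Wittig reaction (NaHMDS, 2 equiv, THF, −78 °C to rt, then 3-methylbutanal) would give (Z)-11-methyldodec-8-enoic acid F5. Hydrogenation (H2, Pd/C, EtOAc) would deliver 3.

Step 3. The oxidation may stall at the aldehyde stage because the lipophilic substrate mixes poorly with the aqueous phase. Hemiacetal formation followed by oxidation may also lead to dimeric ester formation. The fallback sets out from 4 and comes back at 8. It buys the carboxyl oxidation level instead of making it, so steps 2 and 3 are both replaced. Acid 4 would be alkylated with commercial tert-butyl 11-bromoundecanoate (K2CO3, DMF, 60 °C) to tert-butyl 11-{[2,3-bis(benzyloxy)benzoyl]oxy}undecanoate F6. Mild acidolysis (85 % H3PO4, toluene, rt) would give 8.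

**Further compounds**
F1 | step 4 | 1-iodo-10-methylundecane | CC(C)CCCCCCCCCI
F2 | step 4 | 10-methylundecylmagnesium iodide | CC(C)CCCCCCCCC[Mg]I
F3 | step 4 | bis(10-methylundecyl)zinc | CC(C)CCCCCCCCC[Zn]CCCCCCCCCC(C)C
F4 | step 1 | (7-carboxyheptyl)triphenylphosphonium bromide | OC(=O)CCCCCCC[P+](c1ccccc1)(c2ccccc2)c3ccccc3.[Br-]
F5 | step 1 | (Z)-11-methyldodec-8-enoic acid | CC(C)C/C=C\CCCCCCC(=O)O
F6 | step 3 | tert-butyl 11-{[2,3-bis(benzyloxy)benzoyl]oxy}undecanoate | CC(C)(C)OC(=O)CCCCCCCCCCOC(=O)c1cccc(OCc2ccccc2)c1OCc3ccccc3
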